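**Plan**
1. Retrosynthesis: after removal of a benzyl cap from the C7 oxygen, ring C (the pyranone) is cut at two bonds at once, C3–C1' (to ring B) and O1–C2, giving an ortho-hydroxyaryl enaminone and the 3,4,5-trimethoxybenzenediazonium ion.
2. The enaminone is cut at C2=C3 into an ortho-hydroxyacetophenone and a formamide acetal, and the acetophenone at its aryl–acetyl bond into 4-methoxyresorcinol, which is isovanillin with the formyl carbon exchanged for oxygen.
3. Forward: ring A (isovanillin) and ring B (3,4,5-trimethoxyaniline) are bought; ring A is oxidised, C-acetylated, benzylated and extended to the enaminone; ring C is the only ring built and closes in the operation that attaches ring B; hydrogenolysis finishes.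
4. Enabling feature: the future C3 is the nucleophilic alpha carbon of a masked beta-ketoaldehyde, exactly where ring B must sit, and the future C2 is an aminomethylene carbon held beside the hydroxyl on C8a, so arylation at C3 is followed by O1–C2 closure with loss of dimethylamine.
5. Stereochemistry: none to control; the target has no stereocentre or stereogenic double bond, and the E geometry of the enaminone is thermodynamic and disappears on ring closure.
6. The benzyl ether is installed only after the Lewis-acid acylation, which an aryl benzyl ether would not reliably survive.

Key step: step 6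

Remark: chromone numbering is used throughout (ring A = benzo ring C4a–C8a, ring B = the 3-aryl group, ring C = the pyranone O1–C2–C3–C4); diazonium salt 9 is assumed to be prepared shortly before use and kept cold and dark.

**Route**

Step 1
Reactants: 1 isovanillin (3-hydroxy-4-methoxybenzaldehyde)
Product: 3 4-methoxybenzene-1,3-diol (4-methoxyresorcinol), via 3-hydroxy-4-methoxyphenyl formate 2 (not isolated)
Conditions: mCPBA (1.2 equiv), CH2Cl2, 0 °C to rt; then MeOH, HCl (cat.), rt, under N2
Reagents that add atoms: mCPBA (3-chloroperoxybenzoic acid), OOC(=O)c1cccc(Cl)c1
Why: Baeyer–Villiger (Dakin-type) oxidation, in which the para-methoxy group gives the aryl ring a higher migratory aptitude than the formyl hydrogen in the Criegee intermediate, so the aldehyde carbon is excised as formate ester 2, which acid-catalysed methanolysis should cleave to the phenol without exposing the oxidisable resorcinol to base.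

Step 2
Reactants: 3 4-methoxybenzene-1,3-diol
Product: 4 1-(2,4-dihydroxy-5-methoxyphenyl)ethanone
Conditions: AcOH (1.5 equiv), BF3·OEt2 (as medium), 85 °C; then aq. NaOAc
Reagents that add atoms: acetic acid, CC(=O)O
Why: Friedel–Crafts (Nencki-type) C-acylation, directed to C6 of 3 because that carbon is ortho to one hydroxyl, para to the other and unhindered, whereas C2 is flanked by two oxygens and C5 is activated only by the methoxy group, and the chelated ketone formed is deactivated towards a second acylation.

Step 3
Reactants: 4 1-(2,4-dihydroxy-5-methoxyphenyl)ethanone
Product: 5 1-(4-benzyloxy-2-hydroxy-5-methoxyphenyl)ethanone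
Conditions: BnBr (1.05 equiv), K2CO3 (1.1 equiv), acetone, reflux
Reagents that add atoms: benzyl bromide, BrCc1ccccc1
Why: Williamson etherification, selective for the C4 hydroxyl because the C2 hydroxyl is locked in a hydrogen bond to the ketone and is the less acidic and less nucleophilic one, as is routine for 2,4-dihydroxyacetophenones.

Step 4
Reactants: 5 1-(4-benzyloxy-2-hydroxy-5-methoxyphenyl)ethanone; 6 N,N-dimethylformamide dimethyl acetal
Product: 7 (E)-1-(4-benzyloxy-2-hydroxy-5-methoxyphenyl)-3-(dimethylamino)prop-2-en-1-one
Conditions: 6 (2 equiv), toluene, 100 °C
Reagents that add atoms: none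
Why: Condensation of the acidic methyl ketone with the amide acetal (enaminone formation) with loss of two molecules of methanol, the E push–pull alkene being the thermodynamic product and the chelated phenol remaining free.

Step 5
Reactants: 8 3,4,5-trimethoxyaniline
Product: 9 3,4,5-trimethoxybenzenediazonium tetrafluoroborate
Conditions: NaNO2 (1.05 equiv), 48% aq. HBF4 (2.5 equiv), H2O, 0 °C; filter, wash with cold Et2O, dry in vacuo
Reagents that add atoms: sodium nitrite, [Na+].[O-]N=O; tetrafluoroboric acid, [H+].F[B-](F)(F)F
Why: Diazotisation of a primary arylamine by nitrous acid generated in situ, with the sparingly soluble tetrafluoroborate salt expected to precipitate from the cold aqueous acid so that it can be collected free of nitrite.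

Step 6
Reactants: 7 (E)-1-(4-benzyloxy-2-hydroxy-5-methoxyphenyl)-3-(dimethylamino)prop-2-en-1-one; 9 3,4,5-trimethoxybenzenediazonium tetrafluoroborate
Product: 11 7-benzyloxy-6-methoxy-3-(3,4,5-trimethoxyphenyl)chromen-4-one, via 2-(dimethylamino)chroman-4-one aminal 10 (not isolated)
Conditions: Ru(bpy)3Cl2·6H2O (2 mol %), degassed MeCN, blue LEDs (450 nm), 20 °C, Ar; 9 (1.5 equiv) added in portions
Reagents that add atoms: none
Why: Photoexcited [Ru(bpy)3]2+ (divalent ruthenium) gives one electron to the diazonium ion of 9, which loses N2, and the resulting 3,4,5-trimethoxyphenyl radical adds to the electron-rich alpha carbon of the push–pull alkene of 7 (the future C3), forming the C3–C1' bond and an alpha-amino radical at the future C2. Trivalent ruthenium (or a further diazonium ion in a short chain) oxidises this radical to the iminium ion, so the process is redox-neutral and the photocatalyst is returned. The hydroxyl on C8a then attacks the iminium carbon in a 6-exo-trig closure (O1–C2, ring C) to give aminal 10, and elimination of dimethylamine across C2–C3 delivers the pyranone, the amine set free also buffering the HBF4 that is formed. The closest known reaction type is the visible-light photoredox Meerwein arylation, which is established on ortho-hydroxyaryl enaminones as a domino alpha-C–H arylation/chromone annulation. No stereocentre is created in 11, since both sp3 carbons of 10 become sp2 on elimination. The selectivity required is C–C bond formation at the alpha carbon in preference to ionic azo coupling there or on ring A and to acid-induced cyclisation of 7 without arylation; base-free conditions, portionwise addition of 9 under continuous irradiation, the donor-tempered electrophilicity of the diazonium ion and the benzyl cap on the C7 oxygen (leaving only the chelated C8a hydroxyl free) should secure it.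

Step 7
Reactants: 11 7-benzyloxy-6-methoxy-3-(3,4,5-trimethoxyphenyl)chromen-4-one
Product: 12 7-hydroxy-6-methoxy-3-(3,4,5-trimethoxyphenyl)chromen-4-one (target)
Conditions: H2 (1 atm), Pd/C (10 wt% palladium on carbon), EtOAc/MeOH, rt; stopped as soon as 11 is consumed
Reagents that add atoms: none
Why: Catalytic hydrogenolysis of the benzylic C–O bond, which on Pd/C is much faster than hydrogenation of the C2=C3 bond of the vinylogous ester, so stopping after one equivalent of H2 should leave the pyranone, the methyl ethers and both arenes untouched.

**Compound list**
1 | isovanillin (3-hydroxy-4-methoxybenzaldehyde) | COc1ccc(C=O)cc1O | starting material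
2 | 3-hydroxy-4-methoxyphenyl formate | COc1ccc(OC=O)cc1O | intermediate
3 | 4-methoxybenzene-1,3-diol (4-methoxyresorcinol) | COc1ccc(O)cc1O | intermediate
4 | 1-(2,4-dihydroxy-5-methoxyphenyl)ethanone | CC(=O)c1cc(OC)c(O)cc1O | intermediate
5 | 1-(4-benzyloxy-2-hydroxy-5-methoxyphenyl)ethanone | CC(=O)c1cc(OC)c(OCc2ccccc2)cc1O | intermediate
6 | N,N-dimethylformamide dimethyl acetal | COC(OC)N(C)C | starting material
7 | (E)-1-(4-benzyloxy-2-hydroxy-5-methoxyphenyl)-3-(dimethylamino)prop-2-en-1-one | CN(C)/C=C/C(=O)c1cc(OC)c(OCc2ccccc2)cc1O | intermediate
8 | 3,4,5-trimethoxyaniline | COc1cc(N)cc(OC)c1OC | starting material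
9 | 3,4,5-trimethoxybenzenediazonium tetrafluoroborate | COc1cc([N+]#N)cc(OC)c1OC.F[B-](F)(F)F | intermediate
10 | 7-benzyloxy-2-(dimethylamino)-6-methoxy-3-(3,4,5-trimethoxyphenyl)chroman-4-one (transient aminal, racemic, C2/C3 configuration undefined and erased on elimination) | COc1cc2c(cc1OCc1ccccc1)OC(N(C)C)C(c1cc(OC)c(OC)c(OC)c1)C2=O | intermediate
11 | 7-benzyloxy-6-methoxy-3-(3,4,5-trimethoxyphenyl)chromen-4-one | COc1cc2c(=O)c(-c3cc(OC)c(OC)c(OC)c3)coc2cc1OCc1ccccc1 | intermediate
12 | 7-hydroxy-6-methoxy-3-(3,4,5-trimethoxyphenyl)chromen-4-one | COc1cc2c(=O)c(-c3cc(OC)c(OC)c(OC)c3)coc2cc1O | target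

**Count**
Total steps: 7. Longest linear sequence: 6 (steps 1, 2, 3, 4, 6, 7); step 5 is the one-step side branch.

**Steps most likely to fail**

Step 6. Ionic azo coupling of the diazonium ion at the enaminone alpha carbon may outrun radical generation. The aryl radical may also be lost to hydrogen abstraction from solvent or the benzylic CH2, and 7 may cyclise under the acid formed before it is arylated. The fallback sets out from 7 and returns at 11, making the same two bonds in two polar/metal-catalysed operations. Treatment of 7 with I2 (CHCl3, rt) should iodinate the alpha carbon and close ring C with loss of dimethylamine, giving 7-benzyloxy-3-iodo-6-methoxychromen-4-one F1. Suzuki–Miyaura coupling of F1 with commercial (3,4,5-trimethoxyphenyl)boronic acid [Pd(PPh3)4 (zerovalent palladium), Na2CO3, DME/H2O, 80 °C] should then forge C3–C1' and give 11.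

Step 1. The peracid may over-oxidise the unprotected, electron-rich phenol ring (quinone formation, ring hydroxylation) in competition with the Baeyer–Villiger pathway, and the resorcinol may be lost to air oxidation during isolation. The fallback sets out from 1 and returns at 3. Acetylation (Ac2O, pyridine, rt) should give 5-formyl-2-methoxyphenyl acetate F2, whose ring is less oxidisable. Baeyer–Villiger oxidation of F2 (mCPBA, CH2Cl2) should give 5-(formyloxy)-2-methoxyphenyl acetate F3. Acid-catalysed methanolysis of both esters (MeOH, HCl cat., reflux, N2) should then release 3.

Step 7. Once the benzyl group is gone, hydrogenation may continue into the C2=C3 bond of the pyranone, or the catalyst may be poisoned and the cleavage stall. The fallback sets out from 11 and gives 12 directly without hydrogen. It is a Lewis-acid debenzylation with BCl3 in the presence of pentamethylbenzene as benzyl-cation scavenger (CH2Cl2, −78 °C). Under these conditions the aryl methyl ethers, none of which is peri to the carbonyl, should be retained. It makes no new compound (entry F0).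

**Further compounds**
F1 | step 6 | 7-benzyloxy-3-iodo-6-methoxychromen-4-one | COc1cc2c(=O)c(I)coc2cc1OCc1ccccc1
F2 | step 1 | 5-formyl-2-methoxyphenyl acetate | COc1ccc(C=O)cc1OC(C)=O
F3 | step 1 | 5-(formyloxy)-2-methoxyphenyl acetate | COc1ccc(OC=O)cc1OC(C)=O
F0 | step 7 | none | none
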